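**Retrosynthetic overview**
1. Sarcrassin D ⇒ C2 carbinol (syn-dehydration gives the diene) ⇒ C1–C2 bond by Lewis-acid carbonyl-ene closure of the 14-membered ring: the terminal isopropylidene attacks a C2 aldehyde, the laboratory counterpart of the cyclase tail-to-head closure.
2. ε-Lactone and both stereocentres ⇒ 7,8-epoxide opened at C8 by the C20 carboxyl with inversion (the biosynthetic epoxy-acid lactonization); the epoxide comes from a Sharpless epoxidation.
3. Ring order: lactone first, carbocycle second. With C7=C8 still present, an electrophilic C2 would close a six-membered ring instead (neral → isopiperitenol mode); early lactonization removes that olefin.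
4. Open chain: C11=C12 by Still–Gennari olefination, C3=C4 by HWE with glyoxal monoacetal, C4–C5 and C12–C13 by phosphonate alkylation; both chain ends come from 5-bromo-2-methylpent-2-ene.

Numbering used for locants: cembrane numbering (C1 carries the isopropyl group, C4 carries CO2Me = C18, C7 = CH–OAc, C8 = C(CH3)–O, C12 carries the lactone C=O = C20).
Assumption: acetaldehyde N,N-dimethylhydrazone (4) and tert-butyl bis(2,2,2-trifluoroethyl)phosphonoacetate (8) are bought as catalogue reagents.

**Route**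

Step 1
Reactants: 1 5-bromo-2-methylpent-2-ene
Product: 2 (2E)-5-bromo-2-methylpent-2-en-1-ol
Conditions: SeO2 (0.3 equiv), t-BuOOH (3 equiv), salicylic acid (0.1 equiv), CH2Cl2, rt
Reagents that add atoms: tert-butyl hydroperoxide CC(C)(C)OO
Why: Catalytic SeO2/t-BuOOH allylic oxidation (ene reaction then [2,3]-shift) attacks the (E)-methyl group at the more substituted olefin terminus, so the (E)-allylic alcohol forms and the primary bromide is untouched.

Step 2
Reactants: 2 (2E)-5-bromo-2-methylpent-2-en-1-ol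
Product: 3 [(2R,3R)-3-(2-bromoethyl)-2-methyloxiran-2-yl]methanol
Conditions: Ti(OiPr)4 (10 mol%), D-(−)-diethyl tartrate (12 mol%), t-BuOOH (2 equiv, anhydrous), 4 Å MS, CH2Cl2, −20 °C
Reagents that add atoms: tert-butyl hydroperoxide CC(C)(C)OO
Why: Katsuki–Sharpless asymmetric epoxidation, in which D-(−)-tartrate delivers oxygen to the face that gives the (2R,3R)-epoxide (= 7R,8R), so both future stereocentres are set here by the catalyst.

Step 3
Reactants: 3 [(2R,3R)-3-(2-bromoethyl)-2-methyloxiran-2-yl]methanol; 4 acetaldehyde N,N-dimethylhydrazone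
Product: 7 3-[(2R,3R)-3-(2-bromoethyl)-2-methyloxiran-2-yl]propanal, via epoxy triflate 5 (not isolated), via alkylated hydrazone 6 (not isolated)
Conditions: Tf2O, 2,6-lutidine, CH2Cl2, −78 °C; then added to 4/LDA, THF, −78 → −40 °C; then CuCl2 (aq), pH 7 phosphate buffer, THF, rt
Reagents that add atoms: trifluoromethanesulfonic anhydride O=S(=O)(OS(=O)(=O)C(F)(F)F)C(F)(F)F (triflyl group, carried only in 5); water O (aldehyde oxygen of 7)
Why: SN2 displacement of the primary epoxy triflate by the lithiated hydrazone (Corey–Enders azaenolate alkylation, the triflate reacting far faster than the bromide or the epoxide) and buffered Cu(II) hydrazone hydrolysis add the C10–C11 aldehyde unit without touching the epoxide stereocentres.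

Step 4
Reactants: 8 tert-butyl 2-[bis(2,2,2-trifluoroethoxy)phosphoryl]acetate; 1 5-bromo-2-methylpent-2-ene
Product: 9 tert-butyl 2-[bis(2,2,2-trifluoroethoxy)phosphoryl]-6-methylhept-5-enoate (racemic)
Conditions: NaH, NaI (cat.), DMSO/THF, rt → 50 °C
Reagents that add atoms: none
Why: SN2 C-alkylation of the stabilised phosphonoacetate anion by the primary homoallylic bromide gives the α-substituted Still–Gennari reagent that carries C12–C15 and the future lactone carbonyl.

Step 5
Reactants: 9 tert-butyl 2-[bis(2,2,2-trifluoroethoxy)phosphoryl]-6-methylhept-5-enoate; 7 3-[(2R,3R)-3-(2-bromoethyl)-2-methyloxiran-2-yl]propanal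
Product: 10 tert-butyl (2Z)-5-[(2R,3R)-3-(2-bromoethyl)-2-methyloxiran-2-yl]-2-(4-methylpent-3-en-1-yl)pent-2-enoate
Conditions: KHMDS, 18-crown-6, THF, −78 °C; then 7, −78 °C
Reagents that add atoms: none
Why: Still–Gennari olefination (electron-poor phosphonate, dissociated potassium enolate, kinetic control) gives the (Z)-trisubstituted enoate with C10 cis to the ester, the geometry the seven-membered lactone needs.

Step 6
Reactants: 10 tert-butyl (2Z)-5-[(2R,3R)-3-(2-bromoethyl)-2-methyloxiran-2-yl]-2-(4-methylpent-3-en-1-yl)pent-2-enoate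
Product: 12 (1R)-3-bromo-1-[(2S)-2-methyl-6-(4-methylpent-3-en-1-yl)-7-oxo-2,3,4,7-tetrahydrooxepin-2-yl]propyl acetate, via hydroxy lactone 11 (not isolated)
Conditions: BF3·OEt2 (0.2 equiv), CH2Cl2, −78 → −20 °C; then Et3N, Ac2O, DMAP (cat.), 0 °C → rt
Reagents that add atoms: acetic anhydride CC(=O)OC(C)=O
Why: Acid-catalysed 7-exo epoxide-opening lactonization by the neighbouring carboxyl group, the laboratory form of the biosynthetic epoxy-acid cyclization: the tert-butyl ester carbonyl attacks the tertiary C8 with inversion and loses isobutene while the C7–O bond is retained, which sets 7R,8S, and the freed C7–OH is acetylated in the same pot.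

Step 7
Reactants: 12 (1R)-3-bromo-1-[(2S)-2-methyl-6-(4-methylpent-3-en-1-yl)-7-oxo-2,3,4,7-tetrahydrooxepin-2-yl]propyl acetate; 13 trimethyl phosphonoacetate
Product: 14 methyl (5R)-5-acetoxy-2-(dimethoxyphosphoryl)-5-[(2S)-2-methyl-6-(4-methylpent-3-en-1-yl)-7-oxo-2,3,4,7-tetrahydrooxepin-2-yl]pentanoate (C2 epimers)
Conditions: NaH, 13 (3 equiv), NaI (cat.), DMF, 50 °C
Reagents that add atoms: none
Why: SN2 alkylation of the soft, weakly basic phosphonoacetate anion at the unhindered primary bromide forms C4–C5 and brings in the C18 ester while lactone and acetate survive.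

Step 8
Reactants: 14 methyl (5R)-5-acetoxy-2-(dimethoxyphosphoryl)-5-[(2S)-2-methyl-6-(4-methylpent-3-en-1-yl)-7-oxo-2,3,4,7-tetrahydrooxepin-2-yl]pentanoate; 15 2,2-dimethoxyacetaldehyde
Product: 17 methyl (2E,5R)-5-acetoxy-5-[(2S)-2-methyl-6-(4-methylpent-3-en-1-yl)-7-oxo-2,3,4,7-tetrahydrooxepin-2-yl]-2-(2-oxoethylidene)pentanoate, via dimethyl acetal 16 (not isolated)
Conditions: NaH, THF, 0 °C; then 15 (dried), 0 °C → rt; then 2 M HCl (aq)/THF, rt
Reagents that add atoms: water O (aldehyde oxygen of 17)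
Why: Horner–Wadsworth–Emmons olefination of the α-alkyl phosphonoacetate gives the (E)-enoate (C2 trans to CO2Me), and the acidic acetal hydrolysis that frees the C2 aldehyde also drains any (Z)-isomer to the more stable (E)-4-oxo-enoate.

Step 9
Reactants: 17 methyl (2E,5R)-5-acetoxy-5-[(2S)-2-methyl-6-(4-methylpent-3-en-1-yl)-7-oxo-2,3,4,7-tetrahydrooxepin-2-yl]-2-(2-oxoethylidene)pentanoate
Product: 18 methyl (3E,7R,8S,11Z)-7-acetoxy-2-hydroxycembra-3,11,15-trien-20,8-olid-18-oate (14-membered ring, C2–OH, C1-isopropenyl; about 1:1 mixture of the 1R,2S and 1S,2R diastereomers)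
Conditions: Me2AlCl (3 equiv), CH2Cl2, −78 → −20 °C, slow addition of 17 to 2 mM
Reagents that add atoms: none
Why: Lewis-acid-promoted type-I carbonyl-ene macrocyclization (Me2AlCl as Lewis acid and proton scavenger; the closest known cases are the analogous ene closures of ω-isopropylidene ynals to 14-membered rings, here extended to an enal): the Al-complexed C2 aldehyde is attacked by the less substituted carbon (C1) of the terminal isopropylidene, the only nucleophilic olefin left in 17, and a methyl hydrogen passes to oxygen through a chair-like six-membered transition state with both ring branches pseudo-equatorial, which forms the C1–C2 bond and the (1R*,2S*) relationship.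

Step 10
Reactants: 18 methyl (3E,7R,8S,11Z)-7-acetoxy-2-hydroxycembra-3,11,15-trien-20,8-olid-18-oate
Product: 19 methyl (3E,7R,8S,11Z)-7-acetoxy-2-hydroxycembra-3,11-dien-20,8-olid-18-oate (1R,2R and 1S,2S diastereomers; same geometry as 18, descriptors change by CIP only)
Conditions: H2 (1 atm), RhCl(PPh3)3 (10 mol%), PhH/EtOH, rt
Reagents that add atoms: none
Why: Homogeneous hydrogenation with Wilkinson's catalyst reduces the 1,1-disubstituted isopropenyl group and leaves the trisubstituted, conjugated C3=C4 and C11=C12 olefins alone, which gives the isopropyl group.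

Step 11
Reactants: 19 methyl (3E,7R,8S,11Z)-7-acetoxy-2-hydroxycembra-3,11-dien-20,8-olid-18-oate
Product: 20 sarcrassin D, methyl (1E,3E,7R,8S,11Z)-7-acetoxycembra-1,3,11-trien-20,8-olid-18-oate
Conditions: Burgess reagent (3 equiv), PhMe, 60 °C
Reagents that add atoms: none
Why: Burgess dehydration (syn Ei elimination of the sulfamate) can only take the C1–H, and from the (1R*,2R*) relationship the syn-periplanar arrangement puts C14 cis to C3 and the isopropyl group trans to C3 (1E), giving the conjugated dienoate while both diastereomers of 19 converge on one product.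

**Compound list**
1 | 5-bromo-2-methylpent-2-ene | CC(C)=CCCBr | starting material
2 | (2E)-5-bromo-2-methylpent-2-en-1-ol | OC/C(C)=C/CCBr | intermediate
3 | [(2R,3R)-3-(2-bromoethyl)-2-methyloxiran-2-yl]methanol | OC[C@@]1(C)O[C@@H]1CCBr | intermediate
4 | acetaldehyde N,N-dimethylhydrazone | C/C=N/N(C)C | starting material
5 | [(2R,3R)-3-(2-bromoethyl)-2-methyloxiran-2-yl]methyl trifluoromethanesulfonate | O=S(=O)(OC[C@@]1(C)O[C@@H]1CCBr)C(F)(F)F | intermediate (not isolated)
6 | 3-[(2R,3R)-3-(2-bromoethyl)-2-methyloxiran-2-yl]propanal N,N-dimethylhydrazone | CN(C)/N=C/CC[C@@]1(C)O[C@@H]1CCBr | intermediate (not isolated)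
7 | 3-[(2R,3R)-3-(2-bromoethyl)-2-methyloxiran-2-yl]propanal | O=CCC[C@@]1(C)O[C@@H]1CCBr | intermediate
8 | tert-butyl 2-[bis(2,2,2-trifluoroethoxy)phosphoryl]acetate | CC(C)(C)OC(=O)CP(=O)(OCC(F)(F)F)OCC(F)(F)F | starting material
9 | tert-butyl 2-[bis(2,2,2-trifluoroethoxy)phosphoryl]-6-methylhept-5-enoate (racemic) | CC(C)=CCCC(C(=O)OC(C)(C)C)P(=O)(OCC(F)(F)F)OCC(F)(F)F | intermediate
10 | tert-butyl (2Z)-5-[(2R,3R)-3-(2-bromoethyl)-2-methyloxiran-2-yl]-2-(4-methylpent-3-en-1-yl)pent-2-enoate | CC(C)=CCC/C(C(=O)OC(C)(C)C)=C/CC[C@@]1(C)O[C@@H]1CCBr | intermediate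
11 | (7S)-7-[(1R)-3-bromo-1-hydroxypropyl]-7-methyl-3-(4-methylpent-3-en-1-yl)-6,7-dihydro-5H-oxepin-2-one | CC(C)=CCCC1=CCC[C@](C)(OC1=O)[C@H](O)CCBr | intermediate (not isolated)
12 | (1R)-3-bromo-1-[(2S)-2-methyl-6-(4-methylpent-3-en-1-yl)-7-oxo-2,3,4,7-tetrahydrooxepin-2-yl]propyl acetate | CC(C)=CCCC1=CCC[C@](C)(OC1=O)[C@H](OC(C)=O)CCBr | intermediate
13 | trimethyl phosphonoacetate | COC(=O)CP(=O)(OC)OC | starting material
14 | methyl (5R)-5-acetoxy-2-(dimethoxyphosphoryl)-5-[(2S)-2-methyl-6-(4-methylpent-3-en-1-yl)-7-oxo-2,3,4,7-tetrahydrooxepin-2-yl]pentanoate (C2 epimers) | CC(C)=CCCC1=CCC[C@](C)(OC1=O)[C@H](OC(C)=O)CCC(C(=O)OC)P(=O)(OC)OC | intermediate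
15 | 2,2-dimethoxyacetaldehyde | COC(OC)C=O | starting material
16 | methyl (2E,5R)-5-acetoxy-2-(2,2-dimethoxyethylidene)-5-[(2S)-2-methyl-6-(4-methylpent-3-en-1-yl)-7-oxo-2,3,4,7-tetrahydrooxepin-2-yl]pentanoate | CC(C)=CCCC1=CCC[C@](C)(OC1=O)[C@H](OC(C)=O)CC/C(C(=O)OC)=C\C(OC)OC | intermediate (not isolated)
17 | methyl (2E,5R)-5-acetoxy-5-[(2S)-2-methyl-6-(4-methylpent-3-en-1-yl)-7-oxo-2,3,4,7-tetrahydrooxepin-2-yl]-2-(2-oxoethylidene)pentanoate | CC(C)=CCCC1=CCC[C@](C)(OC1=O)[C@H](OC(C)=O)CC/C(C(=O)OC)=C\C=O | intermediate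
18 | methyl (1R,2S,3E,7R,8S,11Z)-7-acetoxy-2-hydroxycembra-3,11,15-trien-20,8-olid-18-oate (drawn; formed together with its 1S,2R diastereomer) | COC(=O)/C1=C/[C@H](O)[C@@H](C(C)=C)CCC2=CCC[C@](C)(OC2=O)[C@H](OC(C)=O)CC1 | intermediate
19 | methyl (1R,2R,3E,7R,8S,11Z)-7-acetoxy-2-hydroxycembra-3,11-dien-20,8-olid-18-oate (drawn; together with its 1S,2S diastereomer) | COC(=O)/C1=C/[C@H](O)[C@@H](C(C)C)CCC2=CCC[C@](C)(OC2=O)[C@H](OC(C)=O)CC1 | intermediate
20 | sarcrassin D, methyl (1E,3E,7R,8S,11Z)-7-acetoxycembra-1,3,11-trien-20,8-olid-18-oate | COC(=O)/C1=C/C=C(/C(C)C)CCC2=CCC[C@](C)(OC2=O)[C@H](OC(C)=O)CC1 | target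

**Count**
Total steps: 11. Longest linear sequence: 10 steps (1 → 2 → 3 → 7 → 10 → 12 → 14 → 17 → 18 → 19 → 20; step 4 is the one-step side branch).

**Three steps most likely to fail, with fallbacks**

Step 9 (macrocyclic carbonyl-ene). The risks are oligomerization, methyl transfer from aluminium and conjugate pathways of the enal. The fallback sets out from 17 and comes back at 18. The terminal isopropylidene of 17 is chlorinated in the ene sense (NCS, cat. PhSeCl, CH2Cl2, rt) to give the rearranged secondary allylic chloride methyl (2E,5R)-5-acetoxy-5-[(2S)-6-(3-chloro-4-methylpent-4-en-1-yl)-2-methyl-7-oxo-2,3,4,7-tetrahydrooxepin-2-yl]-2-(2-oxoethylidene)pentanoate F1. CrCl2 in THF at high dilution then closes the ring by an intramolecular Nozaki–Hiyama allylation: the allylchromium adds through its more substituted carbon (C1) to the C2 aldehyde and delivers 18. This replaces the electrophilic ene closure by a reductive, nucleophilic one at the same bond. If it gives the other C1/C2 relationship, step 11 is run through the fallback below.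

Step 11 (dehydration, C1=C2 geometry). The outcome depends on the C1/C2 relationship predicted for step 9, and a Burgess reagent can also give urethane or transposed products with allylic alcohols. The fallback sets out from 19 and comes back at 20. 19 is converted with ClCO2Me/pyridine into the allylic carbonate methyl (3E,7R,8S,11Z)-7-acetoxy-2-[(methoxycarbonyl)oxy]cembra-3,11-dien-20,8-olid-18-oate F2. Pd(OAc)2/PPh3 in dioxane at 80 °C then ionises it to the π-allyl complex, which eliminates to the conjugated diene 20 (palladium-catalysed 1,4-elimination). Because the π-allyl intermediate can equilibrate, both diastereomers can drain to the less strained (1E,3E)-dienoate.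

Step 6 (epoxide-opening lactonization through the tert-butyl ester). The risks are Meinwald rearrangement of the trisubstituted epoxide and slow seven-membered participation. The fallback sets out from 7 and comes back at 12; it opens the epoxide with a free acid instead. Commercial methyl bis(2,2,2-trifluoroethyl)phosphonoacetate is alkylated with 1 (NaH) to the phosphonate methyl 2-[bis(2,2,2-trifluoroethoxy)phosphoryl]-6-methylhept-5-enoate F3. Still–Gennari olefination of 7 with it gives the methyl ester methyl (2Z)-5-[(2R,3R)-3-(2-bromoethyl)-2-methyloxiran-2-yl]-2-(4-methylpent-3-en-1-yl)pent-2-enoate F4. Me3SnOH in 1,2-dichloroethane at 70 °C hydrolyses it to the epoxy acid (2Z)-5-[(2R,3R)-3-(2-bromoethyl)-2-methyloxiran-2-yl]-2-(4-methylpent-3-en-1-yl)pent-2-enoic acid F5. Catalytic camphorsulfonic acid in CH2Cl2 then closes the lactone by attack of the acid at C8 to give 11, which is acetylated (Ac2O, Et3N, DMAP) to 12.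

**Further compounds**
F1 | step 9 | methyl (2E,5R)-5-acetoxy-5-[(2S)-6-(3-chloro-4-methylpent-4-en-1-yl)-2-methyl-7-oxo-2,3,4,7-tetrahydrooxepin-2-yl]-2-(2-oxoethylidene)pentanoate (epimers at the C–Cl carbon) | C=C(C)C(Cl)CCC1=CCC[C@](C)(OC1=O)[C@H](OC(C)=O)CC/C(C(=O)OC)=C\C=O
F2 | step 11 | methyl (1R,2R,3E,7R,8S,11Z)-7-acetoxy-2-[(methoxycarbonyl)oxy]cembra-3,11-dien-20,8-olid-18-oate (drawn; together with its 1S,2S diastereomer) | COC(=O)/C1=C/[C@H](OC(=O)OC)[C@@H](C(C)C)CCC2=CCC[C@](C)(OC2=O)[C@H](OC(C)=O)CC1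
F3 | step 6 | methyl 2-[bis(2,2,2-trifluoroethoxy)phosphoryl]-6-methylhept-5-enoate (racemic) | CC(C)=CCCC(C(=O)OC)P(=O)(OCC(F)(F)F)OCC(F)(F)F
F4 | step 6 | methyl (2Z)-5-[(2R,3R)-3-(2-bromoethyl)-2-methyloxiran-2-yl]-2-(4-methylpent-3-en-1-yl)pent-2-enoate | CC(C)=CCC/C(C(=O)OC)=C/CC[C@@]1(C)O[C@@H]1CCBr
F5 | step 6 | (2Z)-5-[(2R,3R)-3-(2-bromoethyl)-2-methyloxiran-2-yl]-2-(4-methylpent-3-en-1-yl)pent-2-enoic acid | CC(C)=CCC/C(C(O)=O)=C/CC[C@@]1(C)O[C@@H]1CCBr
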